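Atom numbering is that of the germacrane skeleton: C1 ketone, C4–C5 epoxide (C15 methyl on C4), C6 lactone carbinol, C7=C11 butenolide alkene, C12 lactone carbonyl, C13 acetoxymethyl carbon, C8 ester carbinol, C10 acetoxy carbon (C14 methyl).

## Analysis of the target

The target is a germacranolide: a ten-membered carbocycle C1–C10 fused across C6–C7 to a butenolide (O–C12(=O)–C11=C7). It carries a C1 ketone, a C4–C5 epoxide, an acetoxymethyl group on C11, a methacrylate on O8 and a quaternary C10 with a methyl and an acetoxy group. There are five stereocentres (4R, 5S, 6R, 8S, 10R). The epoxide is cis, so it derives from a Z C4=C5 alkene, and it lies on the side of the lactone oxygen when H-6 eclipses C3. C6 and C8 flank the planar C7 and talk to each other only through the ring conformation, and C10 is remote from both. The sensitive groups are the epoxide next to the lactone carbinol (acid), H-6 of the butenolide (base gives a furanolate that can attack C1 across the ring or expel the C13 acetate), the tertiary α-acetoxy ketone, three different esters that rule out any hydrolysis, and the polymerisable methacrylate. The difficulties are the medium ring with a Z trisubstituted alkene, the tetrasubstituted C7=C11 alkene whose geometry has to be set, and the two adjacent fully substituted carbons C1 and C10 whose oxygens must be told apart. The strategy rests on one feature: C1 and C6 lie opposite each other across the ten-membered ring, so a C1–C6 bond turns the carbocycle into a decalin (ring A: C1–C6, ring B: C1, C6–C10). The cyclohexene of ring A enforces the Z C4=C5 geometry, and C6, flanked by C4=C5 and C7=C11, is the carbon that a C1 alkoxy radical releases most easily.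

## Retrosynthetic reasoning

**27 to 24.** The three most fragile features are removed first. The epoxide of 27 is traced to the Z alkene of 26, the methacrylate to alcohol 25, and 25 to silyl ether 24. The epoxide is put in last so that it never meets fluoride or an acylating base. The forward epoxidation has to choose the one electron-rich alkene and its outer face.

**24 to 21.** The C6–O bond is cut and C1 is joined to C6. This gives decalinol 21, a tertiary alcohol whose ester sits on C11 cis to C6. Nowhere else does one bond remove the medium ring, fix the Z alkene and leave the lactone atoms in place. Forward, a C1 alkoxy radical must break C1–C6 and the C6 radical must be oxidised and captured by the C12 carboxyl. The acid is carried as its methyl ester, because the free hydroxy acid would close onto O1 as a δ-lactone. C1 and C6 are erased or reset in this step, so 21 need not be a single diastereomer at these two centres.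

**21 to 18.** Acetate and silyl adjustments lead from 21 through 20 to 19. Ring A of 19 is cut at C4=C5, which gives diene 18 with a vinyl group on C6 and a 3-methylbut-3-enyl chain on C1. Ring-closing metathesis can only give the Z ring alkene.

**18 to 17.** C6–C7 and C11–C12 are cut together, which leads to the allylic acetate and alkyne of 17. A syn addition of an allyl–metal bond across the alkyne, followed by carbonylation with retention, is the one disconnection that sets the tetrasubstituted alkene stereospecifically. An olefination of a C7 ketone could not do this. The forward step has to close ring B in the 6-exo mode and put the ester cis to C6.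

**17 to 12 and 14.** The C1–C6 bond is cut as a carbonyl addition: ketone 12 plus the three-carbon bromide 14, by way of alcohol 16. Fragment 14 brings C5, C6 and the allylic leaving group in one piece, and it is one step from 13.

**12 to 8 and 9.** The C10 acetate is placed at the ketone stage (11 to 12), before the C1 carbinol exists. This is how the two adjacent tertiary oxygens are told apart without protecting-group exchange. The C1–C2 bond comes from Weinreb amide 8 and Grignard reagent 10, made from 9.

**8 to 2 and 3.** The C8 carbinol is 1,3 to C10, where substrate control is unreliable, so it is set by catalyst-controlled reduction of ynone 5 (6, then 7, then 8). Ynone 5 comes from acid chloride 4 and alkyne 3, which forms C7–C8 and brings C11 and C13.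

**2 to 1.** Acid 2 is the acetonide of 1. Compound 1 supplies C10 with its methyl group and oxygen in the right configuration, C9, and C1 and C8 at the carboxyl level. The acetonide differentiates the two carboxyl groups.

## Alternatives that were turned down

**Alternative 1:** The carbocycle is cut at C6–C7 and regrown into a thirteen-membered cyclic allyl ether in which oxygen links C6 to C13. Forward, tin–lithium exchange makes an α-oxy carbanion at C6, and a [2,3]-Wittig shift forms C6–C7 while O–C13 breaks. This contracts the ring and would give cyclodecenol A1.
- For: no direct closure of a ten-membered ring is needed, the shift is concerted and runs cold, and the C6 carbinol appears in the right place. Ring contractions of this type are well established for medium carbocycles, so on precedent this key step is stronger than the one chosen.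
- Against: A1 has C7 as an sp3 centre with a 2-propenyl branch. The branch must still be oxidised to the acid level, lactonised, and the double bond moved into the tetrasubstituted C7=C11 position. The C1 ketone and the C10 and C13 acetates are still masked. The large ether ring needs its own macrocyclisation, and the C7 configuration set by the shift is later destroyed.
- Comparison: the chosen cascade is less certain, but it delivers ketone, lactone and the correct alkene position together and leaves three steps to the target, where A1 would need many more.

**Alternative 2:** C1–C10 and C8–C9 are cut. Forward, a [2+2] photocycloaddition of an eight-membered-ring enone with isopropenyl acetate A3 closes a cyclobutane and gives photoadduct A2. A later retro-aldol opening would expand it to the ten-membered 1,5-diketone.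
- For: an eight-membered ring is easier to make than a ten-membered one, and C10 arrives with its methyl and acetoxy groups from a cheap partner. On that point it is more direct than the chiral-pool entry used here.
- Against: the cycloaddition is intermolecular and uses a 1,1-disubstituted enol acetate, so head-to-head regiochemistry and the facial course must both be right, and C10 is created with no clear control element. A2 has no oxygen at C8 and no butenolide, so C8 must be oxidised later beside two enolisable positions and the lactone built afterwards. The epoxide and the benzylic ether must also survive irradiation.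
- Comparison: the chosen route takes C10 from 1 and sets C8 with a catalyst, and its key step makes the lactone itself.

**Alternative 3:** The ring is cut at C7–C8. Forward, under Nozaki–Hiyama–Kishi conditions the alkenyl iodide of a β-iodobutenolide adds to a C8 aldehyde, which closes the ten-membered ring and gives alcohol A4.
- For: it is the most convergent plan, A4 is one acylation from the target, and the reaction type is known for medium rings and tolerates ketone, epoxide and esters. After the key step it is clearly shorter than the chosen route.
- Against: a ten-membered closure pays full entropic and transannular cost. C8 is created in the closure and has only the folded chain to steer it toward 8S. The open-chain aldehyde is β to the C10 acetate and prone to elimination. The acyclic precursor must carry the epoxide, the iodobutenolide and all other stereocentres through a long linear sequence.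
- Comparison: the chosen strategy sets C8 early with a catalyst, obtains the Z alkene by construction, and pays for the medium ring with a fragmentation driven by a stabilised radical.

Key step: step 15

Remark on the chemistry: C1 and C6 of compounds 16–23 are formed without control and are left unspecified in the structures, because both centres are erased or reset in step 15 and every diastereomer converges on 24. Compounds 3, 9 and 13 are taken as commercial.

## Route

Step 1
Reactants: 1 (R)-citramalic acid
Product: 2 2-[(4R)-2,2,4-trimethyl-5-oxo-1,3-dioxolan-4-yl]acetic acid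
Conditions: 2,2-dimethoxypropane, TsOH (cat.), rt
Reagents that add atoms: 2,2-dimethoxypropane, COC(C)(C)OC
Why: Acetonide formation of an α-hydroxy acid; the five-membered dioxolanone is preferred over the six-membered alternative, so the C1 carboxyl and the C10 hydroxyl are masked together, the C8 carboxyl stays free and the stereocentre is untouched.

Step 2
Reactants: 2 dioxolanone acid; 3 tert-butyldimethyl(prop-2-yn-1-yloxy)silane
Product: 5 (5R)-5-[5-(tert-butyldimethylsilyloxy)-2-oxopent-3-yn-1-yl]-2,2,5-trimethyl-1,3-dioxolan-4-one, via acid chloride 4 (not isolated)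
Conditions: (COCl)2, DMF (cat.), CH2Cl2, 0 °C to rt; then 3, PdCl2(PPh3)2 (cat.), CuI (cat.), Et3N, THF, rt
Reagents that add atoms: none
Why: Acyl Sonogashira coupling of an acid chloride with a terminal alkyne forms C7–C8 and brings C11 and C13; the mild copper acetylide leaves the electrophilic dioxolanone carbonyl alone, which a lithium acetylide would not.

Step 3
Reactants: 5 ynone
Product: 6 (5R)-5-[(2S)-5-(tert-butyldimethylsilyloxy)-2-hydroxypent-3-yn-1-yl]-2,2,5-trimethyl-1,3-dioxolan-4-one
Conditions: Ru[(S,S)-TsDPEN](p-cymene) (cat.), i-PrOH, rt
Reagents that add atoms: none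
Why: Noyori asymmetric transfer hydrogenation of an alkynyl ketone under base-free conditions; the catalyst, not the remote C10 centre, sets C8, and the (S,S) ligand is expected to give the S carbinol by analogy with simple alkyl alkynyl ketones (the mirror-image catalyst is the remedy if the sense is reversed).

Step 4
Reactants: 6 propargylic alcohol
Product: 7 C8 triisopropylsilyl ether of 6
Conditions: TIPSOTf, 2,6-lutidine, CH2Cl2, −78 to 0 °C
Reagents that add atoms: triisopropylsilyl trifluoromethanesulfonate, CC(C)[Si](C(C)C)(C(C)C)OS(=O)(=O)C(F)(F)F
Why: Silylation of a secondary alcohol; the bulky silyl group is chosen so that it outlasts the later removal of a primary tert-butyldimethylsilyl and a tertiary triethylsilyl ether, and early protection stops O8 from lactonising onto the dioxolanone.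

Step 5
Reactants: 7 dioxolanone
Product: 8 (2R,4S)-7-(tert-butyldimethylsilyloxy)-2-hydroxy-N-methoxy-N,2-dimethyl-4-(triisopropylsilyloxy)hept-5-ynamide
Conditions: MeNHOMe·HCl, i-PrMgCl, THF, −20 to 0 °C
Reagents that add atoms: N,O-dimethylhydroxylamine hydrochloride, CNOC.Cl
Why: Aminolysis of the activated dioxolanone carbonyl by the magnesium amide (Weinreb amide formation) releases acetone and the C10 tertiary alcohol; the quaternary centre cannot epimerise.

Step 6
Reactants: 8 Weinreb amide; 9 4-bromo-2-methylbut-1-ene
Product: 11 (6R,8S)-11-(tert-butyldimethylsilyloxy)-6-hydroxy-2,6-dimethyl-8-(triisopropylsilyloxy)undec-1-en-9-yn-5-one, via Grignard reagent 10 (not isolated)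
Conditions: 9, Mg, THF, rt; then 8, THF, 0 °C to rt (excess 10)
Reagents that add atoms: none
Why: Weinreb ketone synthesis forms C1–C2 and brings C2–C4 and C15; the first equivalent of 10 deprotonates the C10 hydroxyl and the chelated tetrahedral intermediate prevents a second addition.

Step 7
Reactants: 11 α-hydroxy ketone
Product: 12 (6R,8S)-11-(tert-butyldimethylsilyloxy)-2,6-dimethyl-5-oxo-8-(triisopropylsilyloxy)undec-1-en-9-yn-6-yl acetate
Conditions: Ac2O, DMAP, Et3N, CH2Cl2, rt to 40 °C
Reagents that add atoms: acetic anhydride, CC(=O)OC(C)=O
Why: DMAP-catalysed acetylation of a tertiary α-ketol; O10 is the only free hydroxyl, so the C10 acetate is installed before the C1 carbinol exists and the two tertiary oxygens never have to be distinguished.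

Step 8
Reactants: 13 acrolein
Product: 14 3-bromoprop-1-en-1-yl acetate (E/Z mixture)
Conditions: AcBr, ZnCl2 (cat.), CH2Cl2, −20 °C to rt
Reagents that add atoms: acetyl bromide, CC(=O)Br
Why: 1,4-Addition of acetyl bromide to the enal (bromide to the β-carbon, acyl to oxygen) gives the γ-bromo enol acetate; both geometric isomers lead to the same allylindium reagent.

Step 9
Reactants: 12 α-acetoxy ketone; 14 3-bromoprop-1-en-1-yl acetate
Product: 16 C1 tertiary alcohol carrying a C6 acetoxy group and a C5 vinyl group (mixture at C1 and C6), via allylindium reagent 15 (not isolated)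
Conditions: In powder, THF/sat. aq. NH4Cl, rt
Reagents that add atoms: none
Why: Barbier-type α-acetoxyallylation: indium inserts into the allylic bromide and the γ-acetoxyallylindium adds to the ketone through its oxygen-bearing carbon, which forms C1–C6 and places the allylic leaving group; the esters tolerate the reagent and the protic medium protonates the C1 alkoxide before it can attack the neighbouring C10 acetate. The configurations at C1 and C6 are not controlled and need not be.

Step 10
Reactants: 16 tertiary alcohol
Product: 17 C1 triethylsilyl ether of 16
Conditions: TESOTf, 2,6-lutidine, CH2Cl2, −78 to 0 °C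
Reagents that add atoms: triethylsilyl trifluoromethanesulfonate, CC[Si](CC)(CC)OS(=O)(=O)C(F)(F)F
Why: Silyl triflate silylation of a hindered tertiary alcohol; O1 must be blocked in step 11, where a free hydroxyl would capture the acylpalladium as a δ-lactone.

Step 11
Reactants: 17 allylic acetate with tethered alkyne
Product: 18 ring B diene ester: methyl ester on C11 cis to C6, C6 vinyl, C1 triethylsilyl ether (mixture at C1 and C6)
Conditions: Pd2(dba)3 (cat.), PPh3, CO (3 atm), MeOH/THF, 50 °C
Reagents that add atoms: carbon monoxide, [C-]#[O+]; methanol, CO
Why: Palladium-ene cyclisation with carbonylative capture: zerovalent palladium ionises the allylic acetate, and the η3-allyl complex, free to change face through its unsubstituted end, adds through C6 across the alkyne in a 6-exo syn insertion that leaves palladium on C11 cis to C6. CO insertion and methanolysis then put the ester cis to C6 and the silyloxymethyl group cis to C8, which fixes the C7=C11 geometry; the silyl ether on C13 is a poor leaving group, so the alkenylpalladium should not collapse to an allene.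

Step 12
Reactants: 18 diene
Product: 19 decalin with C4=C5 in ring A (C1 triethylsilyl ether, C13 tert-butyldimethylsilyl ether, C8 triisopropylsilyl ether)
Conditions: second-generation Hoveyda–Grubbs catalyst RuCl2(H2IMes)(=CH-C6H4-2-O-i-Pr) (cat.), toluene, 80 °C
Reagents that add atoms: none
Why: Ring-closing metathesis of the C6 vinyl group with the 1,1-disubstituted alkene closes ring A as a trisubstituted cyclohexene, which can only be Z; the tetrasubstituted enoate is inert and either relative arrangement at C1 and C6 can close.

Step 13
Reactants: 19 tris-silyl ether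
Product: 20 C1,C13-diol (C8 triisopropylsilyl ether retained)
Conditions: HF·pyridine, pyridine, THF, 0 °C to rt
Reagents that add atoms: none
Why: Fluoride desilylation cleaves the tertiary triethylsilyl and the primary tert-butyldimethylsilyl ether and leaves the hindered secondary triisopropylsilyl ether; the buffered, non-basic medium avoids acetyl migration from O10 to O1 and lactonisation of O1 onto the ester.

Step 14
Reactants: 20 diol
Product: 21 decalinol precursor: C1 tertiary alcohol, C4=C5, C7=C11 with methyl ester cis to C6, C13 and C10 acetates, C8 triisopropylsilyl ether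
Conditions: Ac2O, pyridine, CH2Cl2, 0 °C
Reagents that add atoms: acetic anhydride, CC(=O)OC(C)=O
Why: Selective acetylation of the primary allylic alcohol; the hindered tertiary C1 hydroxyl does not react under these conditions.

Step 15
Reactants: 21 decalinol
Product: 24 4,5-deoxy target as its C8 triisopropylsilyl ether, via hypoiodite 22 (not isolated), via allylic iodide 23 (not isolated)
Conditions: PhI(OAc)2, I2, CH2Cl2/cyclohexane, visible light, 15 °C; then 40 °C
Reagents that add atoms: none
Why: Proposed new method: PhI(OAc)2 and I2 form acetyl hypoiodite, which turns the C1 hydroxyl into hypoiodite 22; light cleaves O–I, and the C1 alkoxy radical breaks the C1–C6 ring-fusion bond, which opens rings A and B into the ten-membered C1 ketone and a radical spread over C4, C6, C11 and the ester. Iodine-atom transfer gives allylic iodide 23 (or trivalent iodine oxidises the radical to the cation), the cis ester carbonyl oxygen attacks C6 in a 5-exo closure, and iodide takes the methyl group from the dialkoxycarbenium ion as methyl iodide, so that the O–C6 bond and the butenolide are formed. The closest known reactions are the hypoiodite ring expansion of fused tertiary cycloalkanols to medium-ring ketones and the lactonisation of γ-halo (Z)-enoates; their union through a pentadienyl radical in one flask is not known. Scission has to take C1–C6 and not C1–C10 or C1–C2: only C1–C6 leads to an allylic, ester-conjugated radical, the C10 acetoxy group stabilises the alternative tertiary radical poorly, and C1–C2 would give a primary radical. The ten-membered ring is formed by this fragmentation and not by a closure, and its C4=C5 bond is Z because it was the cyclohexene bond of ring A; fast iodine transfer at low temperature should keep it so. Because C7=C11 was fixed in step 11 with the ester cis to C6, C6 is the only end of the allylic system within reach of the carbonyl oxygen, which secures O–C6 over O–C4 closure or capture by acetate. The new C6 centre is set by C8: allylic 1,3-strain with C13 puts H-8 in the plane of the enoate, C9 and C5 then leave that plane on the same side, and closure on C6 gives the 6S configuration of 24 (6R in the target after the change of priorities); as the allylic C6–O bond can ionise again under the conditions, this should also be the equilibrium product. All diastereomers of 21 give the same radical and converge, and the ring alkene is protected from addition of acetyl hypoiodite by adding the reagents in portions under irradiation in a non-polar medium.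

Step 16
Reactants: 24 silyl ether
Product: 25 C8 alcohol (4,5-deoxy, 8-hydroxy compound)
Conditions: HF·pyridine, THF, rt
Reagents that add atoms: none
Why: Fluoride desilylation under non-basic conditions, which spares H-6 of the butenolide, the acetates and the α-acetoxy ketone; the butenolide cannot migrate to O8 because C12 is held cis to C6.

Step 17
Reactants: 25 alcohol
Product: 26 4,5-deoxy target (C8 methacrylate)
Conditions: methacryloyl chloride, Et3N, DMAP (cat.), BHT (trace), CH2Cl2, 0 °C
Reagents that add atoms: methacryloyl chloride, C=C(C)C(Cl)=O
Why: DMAP-catalysed acylation of the secondary alcohol; low temperature and short contact with the amine avoid furanolate formation at C6, and the inhibitor suppresses polymerisation.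

Step 18
Reactants: 26 deoxy compound
Product: 27 target, CNP0172381.2
Conditions: dimethyldioxirane, acetone, −20 to 0 °C
Reagents that add atoms: dimethyldioxirane, CC1(C)OO1
Why: Electrophilic epoxidation picks the only electron-rich alkene (C4=C5) over the methacrylate and butenolide alkenes. Attack on the outer face of the Z alkene, anti to C7 and syn to the lactone oxygen in the conformer with H-6 eclipsing C3, should give the 4R,5S epoxide; the neutral, volatile reagent spares the product.

## Compound list

1 | (R)-citramalic acid | OC(=O)C[C@@](C)(O)C(O)=O | starting material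
2 | 2-[(4R)-2,2,4-trimethyl-5-oxo-1,3-dioxolan-4-yl]acetic acid | OC(=O)C[C@@]1(C)OC(C)(C)OC1=O | intermediate
3 | tert-butyldimethyl(prop-2-yn-1-yloxy)silane | C#CCO[Si](C)(C)C(C)(C)C | starting material
4 | 2-[(4R)-2,2,4-trimethyl-5-oxo-1,3-dioxolan-4-yl]acetyl chloride (not isolated) | ClC(=O)C[C@@]1(C)OC(C)(C)OC1=O | intermediate
5 | (5R)-5-[5-(tert-butyldimethylsilyloxy)-2-oxopent-3-yn-1-yl]-2,2,5-trimethyl-1,3-dioxolan-4-one | CC(C)(C)[Si](C)(C)OCC#CC(=O)C[C@@]1(C)OC(C)(C)OC1=O | intermediate
6 | (5R)-5-[(2S)-5-(tert-butyldimethylsilyloxy)-2-hydroxypent-3-yn-1-yl]-2,2,5-trimethyl-1,3-dioxolan-4-one | CC(C)(C)[Si](C)(C)OCC#C[C@@H](O)C[C@@]1(C)OC(C)(C)OC1=O | intermediate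
7 | (5R)-5-[(2S)-5-(tert-butyldimethylsilyloxy)-2-(triisopropylsilyloxy)pent-3-yn-1-yl]-2,2,5-trimethyl-1,3-dioxolan-4-one | CC(C)(C)[Si](C)(C)OCC#C[C@@H](O[Si](C(C)C)(C(C)C)C(C)C)C[C@@]1(C)OC(C)(C)OC1=O | intermediate
8 | (2R,4S)-7-(tert-butyldimethylsilyloxy)-2-hydroxy-N-methoxy-N,2-dimethyl-4-(triisopropylsilyloxy)hept-5-ynamide | CC(C)(C)[Si](C)(C)OCC#C[C@@H](O[Si](C(C)C)(C(C)C)C(C)C)C[C@@](C)(O)C(=O)N(C)OC | intermediate
9 | 4-bromo-2-methylbut-1-ene | C=C(C)CCBr | starting material
10 | (3-methylbut-3-en-1-yl)magnesium bromide (not isolated) | C=C(C)CC[Mg]Br | intermediate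
11 | (6R,8S)-11-(tert-butyldimethylsilyloxy)-6-hydroxy-2,6-dimethyl-8-(triisopropylsilyloxy)undec-1-en-9-yn-5-one | CC(C)(C)[Si](C)(C)OCC#C[C@@H](O[Si](C(C)C)(C(C)C)C(C)C)C[C@@](C)(O)C(=O)CCC(C)=C | intermediate
12 | (6R,8S)-11-(tert-butyldimethylsilyloxy)-2,6-dimethyl-5-oxo-8-(triisopropylsilyloxy)undec-1-en-9-yn-6-yl acetate | CC(C)(C)[Si](C)(C)OCC#C[C@@H](O[Si](C(C)C)(C(C)C)C(C)C)C[C@@](C)(OC(C)=O)C(=O)CCC(C)=C | intermediate
13 | acrolein | C=CC=O | starting material
14 | 3-bromoprop-1-en-1-yl acetate (E/Z) | CC(=O)OC=CCBr | intermediate
15 | (3-acetoxyallyl)indium dibromide, simplest formulation of the trivalent indium reagent (not isolated) | CC(=O)OC=CC[In](Br)Br | intermediate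
16 | adduct of 12: C1 tertiary alcohol with 3-methylbut-3-enyl chain, C6 acetoxy(vinyl)methine, C10 acetate, C8 (S) triisopropylsilyl ether, C13 tert-butyldimethylsilyl ether; mixture at C1 and C6 | CC(C)(C)[Si](C)(C)OCC#C[C@@H](O[Si](C(C)C)(C(C)C)C(C)C)C[C@@](C)(OC(C)=O)C(O)(CCC(C)=C)C(OC(C)=O)C=C | intermediate
17 | C1 triethylsilyl ether of 16; mixture at C1 and C6 | CC(C)(C)[Si](C)(C)OCC#C[C@@H](O[Si](C(C)C)(C(C)C)C(C)C)C[C@@](C)(OC(C)=O)C(O[Si](CC)(CC)CC)(CCC(C)=C)C(OC(C)=O)C=C | intermediate
18 | ring B diene ester: cyclohexane with C7=C11 exocyclic alkene (methyl ester cis to C6, silyloxymethyl cis to C8), C6 vinyl, C1 triethylsilyloxy and 3-methylbut-3-enyl, C10 acetate, C8 (S) triisopropylsilyl ether; mixture at C1 and C6 | COC(=O)/C(CO[Si](C)(C)C(C)(C)C)=C1/[C@@H](O[Si](C(C)C)(C(C)C)C(C)C)C[C@@](C)(OC(C)=O)C(O[Si](CC)(CC)CC)(CCC(C)=C)C1C=C | intermediate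
19 | decalin from 18 with ring A C4=C5 alkene; tris-silyl ether; mixture at C1 and C6 | COC(=O)/C(CO[Si](C)(C)C(C)(C)C)=C1/[C@@H](O[Si](C(C)C)(C(C)C)C(C)C)C[C@@](C)(OC(C)=O)C2(O[Si](CC)(CC)CC)CCC(C)=CC12 | intermediate
20 | C1,C13-diol of 19 (C8 triisopropylsilyl ether kept); mixture at C1 and C6 | COC(=O)/C(CO)=C1/[C@@H](O[Si](C(C)C)(C(C)C)C(C)C)C[C@@](C)(OC(C)=O)C2(O)CCC(C)=CC12 | intermediate
21 | decalinol precursor: 1-hydroxydecalin with C4=C5 alkene, C7 alkylidene methyl ester (ester cis to C6), C13 and C10 acetates, C8 (S) triisopropylsilyl ether, C10 (R); mixture at C1 and C6 | COC(=O)/C(COC(C)=O)=C1/[C@@H](O[Si](C(C)C)(C(C)C)C(C)C)C[C@@](C)(OC(C)=O)C2(O)CCC(C)=CC12 | intermediate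
22 | C1 hypoiodite of 21 (not isolated) | COC(=O)/C(COC(C)=O)=C1/[C@@H](O[Si](C(C)C)(C(C)C)C(C)C)C[C@@](C)(OC(C)=O)C2(OI)CCC(C)=CC12 | intermediate
23 | ten-membered C1 ketone with C6 allylic iodide, Z C4=C5, methyl ester cis to C6 (not isolated) | COC(=O)/C(COC(C)=O)=C1/[C@@H](O[Si](C(C)C)(C(C)C)C(C)C)C[C@@](C)(OC(C)=O)C(=O)CC/C(C)=C\C1I | intermediate
24 | 4,5-deoxy target as its C8 triisopropylsilyl ether (6S,8S,10R; Z C4=C5) | CC(C)[Si](C(C)C)(C(C)C)O[C@H]1C[C@@](C)(OC(C)=O)C(=O)CC/C(C)=C\[C@@H]2OC(=O)C(COC(C)=O)=C12 | intermediate
25 | 4,5-deoxy 8-hydroxy compound | O[C@H]1C[C@@](C)(OC(C)=O)C(=O)CC/C(C)=C\[C@@H]2OC(=O)C(COC(C)=O)=C12 | intermediate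
26 | 4,5-deoxy target (C8 methacrylate) | C=C(C)C(=O)O[C@H]1C[C@@](C)(OC(C)=O)C(=O)CC/C(C)=C\[C@@H]2OC(=O)C(COC(C)=O)=C12 | intermediate
27 | CNP0172381.2 (4R,5S,6R,8S,10R) | C=C(C)C(=O)O[C@H]1C[C@@](C)(OC(C)=O)C(=O)CC[C@@]2(C)O[C@H]2[C@@H]2OC(=O)C(COC(C)=O)=C12 | target

## Step count and least certain steps

Total: 18 steps. Longest linear sequence: 17 steps from 1 (steps 1–7 and 9–18); step 8 is a one-step side branch.

**Step 15 (key step).**
- What may go wrong: acetyl hypoiodite may add to the C4=C5 alkene before the hypoiodite is photolysed. The alkoxy radical may break C1–C10 instead of C1–C6. Rotation within the pentadienyl radical may erode the Z geometry. The allylic iodide may be captured at C4 or by acetate instead of lactonising. Closure may favour the C6 epimer.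
- Remedy for the epimer alone: equilibration of the allylic lactone through its η3-allyl carboxylate with Pd(PPh3)4.
- Fallback with known chemistry, from 21 back to 24: the scission and the C6 oxidation are separated. First, a redox-neutral, light-driven ring opening of the tertiary alcohol by proton-coupled electron transfer ([Ir(dF(CF3)ppy)2(5,5′-d(CF3)bpy)]PF6, collidine, an arenethiol as hydrogen donor, blue light). This involves no electrophilic iodine and should give the ring-opened keto ester with a C6 methylene group F1. Second, Wohl–Ziegler bromination (NBS, AIBN, PhCF3, 70 °C) at the doubly allylic C6 should give the C6 bromide F2. Third, F2 lactonises on warming with AgOTf with loss of methyl bromide, the classical closure of a γ-bromo (Z)-enoate, to give 24.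

**Step 11 (palladium-ene with carbonylation).**
- What may go wrong: insertion of the 1,1-disubstituted alkene instead of the alkyne, β-elimination of the C13 silyloxy group from the alkenylpalladium to an allene, insertion of the C6 vinyl group into the acylpalladium, or direct carbonylation of the allyl complex.
- Fallback, from 17 back to 18: a palladium-catalysed zinc-ene cyclisation (Pd(PPh3)4 cat., Et2Zn, Et2O, 35 °C) turns the allylic acetate into a fluxional allylzinc that adds syn across the alkyne. Iodine quench of the alkenylzinc should give alkenyl iodide F3 with iodine cis to C6. A separate methoxycarbonylation (Pd(OAc)2, dppp, CO, MeOH, Et3N) then gives 18.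

**Step 9 (α-acetoxyallylation).**
- What may go wrong: the stabilised allylindium may be too unreactive toward the hindered α-quaternary ketone, or the ketone may be reduced or its acetate lost.
- Fallback, from 12 back to 19: the ring order is changed.
  - The parent allyl group is added (allyl bromide, In, aqueous THF) to give homoallylic alcohol F4.
  - Ring-closing metathesis gives cyclohexenol F5.
  - Hydroxyl-directed epoxidation (VO(acac)2, t-BuOOH) gives epoxy alcohol F6 with the epoxide cis to O1.
  - TESOTf gives silyl ether F7.
  - Phenylselenide opening at C5 gives hydroxy selenide F8.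
  - Oxidation and syn elimination give tertiary allylic alcohol F9 with C5=C6.
  - Acetylation gives tertiary allylic acetate F10, whose leaving group is trans to the alkyne tether as a cyclic palladium-ene requires.
  - The conditions of step 11 then close ring B with allylic transposition and give 19.

**Step 18 (epoxidation).**
- What may go wrong: poor facial selectivity if the ten-membered ring does not present the outer face as assumed, or over-oxidation.
- Fallback, from 26 back to 27: NBS in aqueous acetone gives bromohydrin F11 (bromine at C5, hydroxyl at C4), and closure with Ag2O puts the epoxide on the face opposite to the one the bromonium ion took. This inverts the facial outcome of direct epoxidation.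

## Further compounds

F1 | step 15 | ten-membered C1 ketone with C6 methylene, Z C4=C5, methyl ester cis to C6, C8 triisopropylsilyl ether | COC(=O)/C(COC(C)=O)=C1/[C@@H](O[Si](C(C)C)(C(C)C)C(C)C)C[C@@](C)(OC(C)=O)C(=O)CC/C(C)=C\C1
F2 | step 15 | C6 bromide of F1 | COC(=O)/C(COC(C)=O)=C1/[C@@H](O[Si](C(C)C)(C(C)C)C(C)C)C[C@@](C)(OC(C)=O)C(=O)CC/C(C)=C\C1Br
F3 | step 11 | ring B alkenyl iodide (iodine on C11 cis to C6, C6 vinyl, C1 triethylsilyl ether) | I/C(CO[Si](C)(C)C(C)(C)C)=C1/[C@@H](O[Si](C(C)C)(C(C)C)C(C)C)C[C@@](C)(OC(C)=O)C(O[Si](CC)(CC)CC)(CCC(C)=C)C1C=C
F4 | step 9 | C1 allyl carbinol from 12 | CC(C)(C)[Si](C)(C)OCC#C[C@@H](O[Si](C(C)C)(C(C)C)C(C)C)C[C@@](C)(OC(C)=O)C(O)(CCC(C)=C)CC=C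
F5 | step 9 | 1-substituted 4-methylcyclohex-3-en-1-ol (ring A) | CC(C)(C)[Si](C)(C)OCC#C[C@@H](O[Si](C(C)C)(C(C)C)C(C)C)C[C@@](C)(OC(C)=O)C1(O)CCC(C)=CC1
F6 | step 9 | C4–C5 epoxide of F5, cis to the C1 hydroxyl | CC(C)(C)[Si](C)(C)OCC#C[C@@H](O[Si](C(C)C)(C(C)C)C(C)C)C[C@@](C)(OC(C)=O)C1(O)CCC2(C)OC2C1
F7 | step 9 | C1 triethylsilyl ether of F6 | CC(C)(C)[Si](C)(C)OCC#C[C@@H](O[Si](C(C)C)(C(C)C)C(C)C)C[C@@](C)(OC(C)=O)C1(O[Si](CC)(CC)CC)CCC2(C)OC2C1
F8 | step 9 | C4 hydroxy C5 phenylselenide from F7 | CC(C)(C)[Si](C)(C)OCC#C[C@@H](O[Si](C(C)C)(C(C)C)C(C)C)C[C@@](C)(OC(C)=O)C1(O[Si](CC)(CC)CC)CCC(C)(O)C([Se]c2ccccc2)C1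
F9 | step 9 | C4 tertiary allylic alcohol with C5=C6 (hydroxyl cis to O1) | CC(C)(C)[Si](C)(C)OCC#C[C@@H](O[Si](C(C)C)(C(C)C)C(C)C)C[C@@](C)(OC(C)=O)C1(O[Si](CC)(CC)CC)CCC(C)(O)C=C1
F10 | step 9 | C4 acetate of F9 | CC(C)(C)[Si](C)(C)OCC#C[C@@H](O[Si](C(C)C)(C(C)C)C(C)C)C[C@@](C)(OC(C)=O)C1(O[Si](CC)(CC)CC)CCC(C)(OC(C)=O)C=C1
F11 | step 18 | bromohydrin of 26 (C4 hydroxyl, C5 bromide) | C=C(C)C(=O)O[C@H]1C[C@@](C)(OC(C)=O)C(=O)CC[C@@](C)(O)[C@H](Br)[C@@H]2OC(=O)C(COC(C)=O)=C12
A1 | alternative 1 | cyclodecenol with C6 hydroxyl and C7 2-propenyl branch (C8 4-methoxybenzyl ether, C10 triethylsilyl ether, C1 dimethyl ketal) | COc1ccc(CO[C@H]2C[C@@](C)(O[Si](CC)(CC)CC)C(OC)(OC)CC/C(C)=C\[C@H](O)[C@@H]2C(=C)CO[Si](C)(C)C(C)(C)C)cc1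
A2 | alternative 2 | bicyclo[6.2.0]decanone photoadduct | O=C1[C@H]2C[C@@](C)(OC(C)=O)[C@@]2(O[Si](C)(C)C(C)(C)C)CC[C@@]3(C)O[C@H]3[C@@H]1OCc1ccc(OC)cc1
A3 | alternative 2 | isopropenyl acetate | CC(=C)OC(C)=O
A4 | alternative 3 | 8-hydroxy compound (target lacking the methacryloyl group) | O[C@H]1C[C@@](C)(OC(C)=O)C(=O)CC[C@@]2(C)O[C@H]2[C@@H]2OC(=O)C(COC(C)=O)=C12
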